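Compound numbers are those of the steps and the compound list below. Chroman numbering is used throughout: O1, C2, C3, C4, C4a, C5–C8, C8a for the pyran-fused ring A; C1′–C6′ for ring B.

## Analysis of the target

Target 14 is a 3,4-dihydro-2H-chromene whose benzo ring (ring A) is an isovalerylphloroglucinol, with hydroxyls at C5 and C7, the 3-methylbutanoyl group at C6 and the third phloroglucinol oxygen serving as O1. C2 carries ring B, a 2,4-diformylphloroglucinol bound through its only unsubstituted carbon (C1′), C3 carries an isopropyl group and C4 is an unsubstituted methylene. The two adjacent stereocentres are (2R) and (3S), which places the aryl and isopropyl groups trans on the pyran ring. The C2–O1 bond is benzylic to a ring with ortho and para hydroxyls and can open to an ortho-quinone methide, so C2 is labile but self-correcting towards trans, whereas C3, a tertiary carbon with no heteroatom attached, is not restored once lost. Other sensitive groups are the two aryl aldehydes, five phenols and an enolisable ketone. The difficulty lies in setting C3 in absolute terms next to a bare methylene, and in making the oxygen para to the acyl group, not one of the two ortho oxygens, become O1. The strategy rests on the C4–C3–C2 unit: C4 is a methylene on C4a (the ring-A carbon ortho to O1), C3 is α to C2, and C2 is at the aldehyde oxidation level. This is the pattern left when a phenol adds through its ortho carbon to the β-carbon of 8 and the α-carbon is then protonated.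

## Retrosynthetic reasoning

**14 ⇒ 13.** The O–CH3 bonds at C5 and C7 are cut last. The two ethers exist so that, of the three ring-A oxygens, only the one para to the ketone is free; this fixes which oxygen becomes O1 in every ring closure. Both ethers are ortho to the C6 carbonyl, so the forward cleavage can use chelation to boron and need not touch O1.

**13 ⇒ 10 + 11 (through 12).** The C2–C1′ and O1–C2 bonds are cut together. This brings in ring B as the intact compound 11, with both formyl groups in place and no protecting groups. C2 is taken back to the aldehyde level, stored as lactol 10. In the forward direction 11 must attack the open aldehyde 9 at carbon, lose water to quinone methide 12, and be recaptured by the ring-A phenol. C2 is set relative to C3 in that closure, under kinetic and thermodynamic preference for trans.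

**10 ⇒ 6 + 8 (through 9).** The C4–C4a bond and the lactol O1–C2 bond are cut, and the C3–H bond is recognised as the stereo-defining bond. Cutting here rather than at C3–C4 or C3–isopropyl uses the innate nucleophilicity of the phenol ortho carbon and delivers all three carbons C4, C3 and C2 at the right oxidation level from one reagent. The two carbons ortho to the hydroxyl of 6 are equivalent and the para carbon is blocked, so no regiochemical question arises. The forward reaction must form C4–C4a by Friedel–Crafts conjugate addition under chiral primary amine catalysis, protonate the resulting enamine on one face, and close the lactol.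

**8 ⇒ 7.** The C=CH2 bond is cut. A one-carbon Mannich methylenation of 7 gives the α-branched acrolein in one step.

**6 ⇒ 5 ⇒ 4 ⇒ 2 + 3.** The phenol is masked as the benzyl ether 5, and the bond between the carbonyl carbon and the isobutyl CH2 is cut at the carbinol stage 4. Building the ketone from aldehyde 2 and Grignard reagent 3 fixes the acyl group para to the oxygen that will become O1. Direct acylation of a simpler phenol lacking the carbonyl carbon would favour the position ortho to the free hydroxyl instead.

**2 ⇒ 1.** The O–benzyl bond is cut. The ether is needed because a free para-hydroxyl would make carbinol 4 a ready precursor of a para-quinone methide. Aldehyde 1 is commercial.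

## Alternatives that were turned down

**Alternative 1: Matteson homologation on a ring-A benzylic boronic ester.**
- Disconnection: the C3–C4 and C3–isopropyl bonds, both made at a boron-bearing carbon.
- Forward key step: the benzylic boronic ester A1 forms an ate complex with dichloromethyllithium A2, and the benzyl group migrates to carbon (C3–C4). The Grignard reagent isopropylmagnesium bromide A3 then adds to boron and its isopropyl group migrates with displacement of chloride (C3–isopropyl), giving the secondary boronic ester A4.
- For: the diol auxiliary built into A1 controls both migrations with a predictability that few methods match. C3 is then stored as a configurationally inert C–B centre, with no epimerisable aldehyde until late. On certainty of the C3 configuration this alternative is stronger than the chosen route.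
- Against: the carbanionic reagents force the ketone to be carried as an alkyne and the phenol as a methoxymethyl ether. A4 still lacks C2, so a second one-carbon homologation and oxidation to the aldehyde must follow. Acetal removal, the ring-B condensation, alkyne hydration and demethylation come after that. The sequence is linear and roughly twice as long.
- Comparison: the chosen route obtains C4–C4a, the C3 centre and the O1–C2 ring at the correct oxidation level in one catalytic step from a four-step phenol. It accepts a less certain stereochemical outcome in exchange, and that risk sits in a single early step.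

**Alternative 2: Aryne annulation of an anti-aldol ester to a flavanone.**
- Disconnection: O1–C8a and C4–C4a.
- Forward key step: fluoride-induced desilylation releases the ring-A aryne from the silyl aryl triflate A5. The caesium alkoxide of the anti-aldol ester A6 adds at C8a, and the aryl anion at C4a attacks the ester, closing the 2,3-trans flavanone A7.
- For: the route is convergent. Both stereocentres come from acyclic aldol chemistry, so the trans relationship does not depend on a ring closure. The C5 methoxy group should direct the alkoxide to C8a. On convergence and on independent control of C2 this alternative is stronger.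
- Against:
  - C4 arrives as a ketone and must be reduced to a methylene beside an acid-labile benzylic C2–O1 bond.
  - In A7, C3 is α to that ketone and β to an aryloxy leaving group, so retro-oxa-Michael opening and enolisation threaten both centres under the basic conditions.
  - The β-alkoxide of A6 can undergo retro-aldol cleavage.
  - Ring B must be carried as a tris-methyl ether bis-acetal, so five methyl ethers and two acetals are removed at the end, and the alkyne must be hydrated.
  - A5 and A6 each need a multi-step synthesis.
- Comparison: the chosen route has C4 as a methylene from the outset, two methyl ethers instead of five, and no redox correction.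

**Alternative 3: Diformylphloroglucinol quinone methide closure on a lactol as the central step.**
- Disconnection: C2–C1′ and O1–C2.
- Forward key step: the C3-configured lactol A8 (the same compound as 10) condenses with the dialdehyde A9 (the same as 11). The resulting ring-B quinone methide is captured by the C8a phenol, giving the dimethyl ether A10 (the same as 13).
- For: ring B enters intact and unprotected, the 2,3-trans relationship corrects itself, and the step is closer to precedent than the key step chosen here. On those points it is as strong as anything available, which is why the same event is kept as step 7.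
- Against: taken as the strategy, it leaves open how A8 and its C3 centre are made. C3 is an α-branched aldehyde carbon in the open form and must be delivered and kept in enantiopure form by other chemistry, for example an auxiliary alkylation of about eight steps.
- Comparison: this is a complement to the chosen strategy, not a competitor. The chosen route supplies what this one lacks: the lactol, with C3 set, in one catalytic operation.

Key step: step 6

Assumption: the face of enamine protonation delivered by a given antipode of the diamine catalyst cannot be assigned with confidence for a phenol nucleophile. The route is written for the diamine enantiomer that gives the (3S) lactol; both are equally accessible from tert-leucine, and the first run shows which is to be used.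

## Route

Step 1
Reactants: 1 4-hydroxy-2,6-dimethoxybenzaldehyde
Product: 2 4-(benzyloxy)-2,6-dimethoxybenzaldehyde
Conditions: BnBr, K2CO3, DMF, rt
Reagents that add atoms: benzyl bromide, BrCc1ccccc1
Why: Williamson etherification of a phenol made acidic by the para formyl group; the benzyl ether survives the Grignard addition and the oxidation, comes off by neutral hydrogenolysis, and prevents the carbinol of step 2 from collapsing to a para-quinone methide.

Step 2
Reactants: 2 4-(benzyloxy)-2,6-dimethoxybenzaldehyde; 3 isobutylmagnesium bromide
Product: 4 rac-1-[4-(benzyloxy)-2,6-dimethoxyphenyl]-3-methylbutan-1-ol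
Conditions: i-BuMgBr (1.5 equiv), THF, −20 °C to 0 °C; then sat. aq. NH4Cl
Reagents that add atoms: none
Why: Grignard 1,2-addition to the aldehyde, helped by chelation of magnesium between the carbonyl and a flanking methoxy group; the carbinol centre is racemic and is erased in step 3, and the crude alcohol is carried on without contact with strong acid because it ionises easily.

Step 3
Reactants: 4 rac-1-[4-(benzyloxy)-2,6-dimethoxyphenyl]-3-methylbutan-1-ol
Product: 5 1-[4-(benzyloxy)-2,6-dimethoxyphenyl]-3-methylbutan-1-one
Conditions: Dess–Martin periodinane, NaHCO3, CH2Cl2, 0 °C to rt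
Reagents that add atoms: none
Why: Dess–Martin oxidation of a secondary benzylic alcohol; the bicarbonate buffer removes the acetic acid that would otherwise ionise the trialkoxybenzylic carbinol, and the ethers are inert.

Step 4
Reactants: 5 1-[4-(benzyloxy)-2,6-dimethoxyphenyl]-3-methylbutan-1-one
Product: 6 1-(4-hydroxy-2,6-dimethoxyphenyl)-3-methylbutan-1-one
Conditions: H2 (1 atm), 10% Pd/C, EtOAc, rt
Reagents that add atoms: none
Why: Hydrogenolysis of the benzyl aryl ether over palladium metal; the ketone is twisted out of conjugation by two ortho methoxy groups and should not be reduced under neutral conditions at 1 atm.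

Step 5
Reactants: 7 isovaleraldehyde (3-methylbutanal)
Product: 8 2-isopropylacrolein (3-methyl-2-methylidenebutanal)
Conditions: 37% aq. CH2O, pyrrolidine (10 mol %), propionic acid (10 mol %), i-PrOH, 45 °C; distillation
Reagents that add atoms: formaldehyde, C=O
Why: Mannich α-methylenation: the enamine of 7 adds to the formaldehyde-derived iminium ion and the Mannich base eliminates the amine; the product has no α-hydrogen, so the reaction stops after one methylene.

Step 6
Reactants: 6 1-(4-hydroxy-2,6-dimethoxyphenyl)-3-methylbutan-1-one; 8 2-isopropylacrolein
Product: 10 (3S)-6-isovaleryl-3-isopropyl-5,7-dimethoxychroman-2-ol (both C2 epimers), via open-chain (S)-aldehyde 9 (not isolated)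
Conditions: 8 (1.1 equiv, slow addition), 3,3-dimethyl-1-(pyrrolidin-1-yl)butan-2-amine·TfOH (20 mol %, using the enantiomer that gives (3S)-10), CHCl3, 0 °C
Reagents that add atoms: none
Why: Proposed new method: the primary amine condenses with 8 to an α-branched iminium ion, for which primary amines are better suited than secondary ones, and the ring-A carbon ortho to the free hydroxyl of 6, activated by that hydroxyl and by the ortho and para methoxy groups, adds to the methylene terminus in a Friedel–Crafts conjugate addition that forms C4–C4a. The closest known reaction types are the primary–tertiary diamine salt-catalysed Friedel–Crafts alkylation of indoles by α-substituted acroleins ending in enantioselective enamine protonation, and the iminium [3+3] annulation of electron-rich phenols with enals to chroman-2-ols; new here is the pairing of a phenol with an α-branched acrolein, so that the stereocentre arises by protonation and not by C–C bond formation. The enamine left after the addition is protonated at C3 by the protonated tertiary amine of the catalyst, held over one face of the enamine, so the catalyst alone controls the new (S) centre. Hydrolysis releases aldehyde 9, which closes onto the neighbouring phenol oxygen by 6-exo-trig hemiacetalisation to lactol 10; the anomeric centre is left uncontrolled because it is rebuilt in step 7. The step needs C- over O-alkylation, which is expected because O-adducts revert by retro-oxa-Michael reaction whereas C-adducts do not, and mono-alkylation, which is favoured by the slow addition of 8 and by the lower reactivity of the etherified product. No regiochemical choice arises, since both carbons ortho to the hydroxyl of 6 are equivalent and the para carbon carries the acyl group. The lactol keeps the concentration of the α-branched aldehyde low and so protects C3 against renewed enamine formation.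

Step 7
Reactants: 10 (3S)-6-isovaleryl-3-isopropyl-5,7-dimethoxychroman-2-ol; 11 2,4-diformylphloroglucinol (2,4,6-trihydroxybenzene-1,3-dicarbaldehyde)
Product: 13 5-[(2R,3S)-5,7-dimethoxy-6-(3-methylbutanoyl)-3-(propan-2-yl)-3,4-dihydro-2H-chromen-2-yl]-2,4,6-trihydroxybenzene-1,3-dicarbaldehyde, via ring-B ortho-quinone methide 12 (not isolated)
Conditions: 11 (1.2 equiv), NaOAc, AcOH, 60 °C
Reagents that add atoms: none
Why: Knoevenagel-type hydroxyalkylation, dehydration and intramolecular oxa-Michael addition: the only unsubstituted carbon of 11 attacks the small equilibrium amount of open aldehyde 9 (C2–C1′), the carbinol loses water to quinone methide 12, and the ring-A phenol adds to the methide carbon (6-exo-trig) to close O1–C2. C2 is set relative to C3, because a chair-like closure places aryl and isopropyl both equatorial and because the product can reopen to 12, so the trans (2R,3S) isomer is also the thermodynamic one. No amine is present, so C3 is not exposed to enamine formation.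

Step 8
Reactants: 13 5-[(2R,3S)-5,7-dimethoxy-6-(3-methylbutanoyl)-3-(propan-2-yl)-3,4-dihydro-2H-chromen-2-yl]-2,4,6-trihydroxybenzene-1,3-dicarbaldehyde
Product: 14 5-[(2R,3S)-5,7-dihydroxy-6-(3-methylbutanoyl)-3-(propan-2-yl)-3,4-dihydro-2H-chromen-2-yl]-2,4,6-trihydroxybenzene-1,3-dicarbaldehyde
Conditions: BCl3 (excess), n-Bu4NI, CH2Cl2, −78 °C to 0 °C; then ice-water
Reagents that add atoms: none
Why: Lewis-acid ether cleavage: both methoxy groups are ortho to the C6 ketone, so boron binds in a six-membered chelate with the carbonyl oxygen and iodide removes each methyl group by SN2 attack, while the non-chelated O1 and the hydrogen-bonded formyl groups should be spared at low temperature. No stereocentre is touched while C2–O1 stays closed, and reclosure after any opening again favours trans.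

## Compound list

1 | 4-hydroxy-2,6-dimethoxybenzaldehyde | O=Cc1c(OC)cc(O)cc1OC | starting material
2 | 4-(benzyloxy)-2,6-dimethoxybenzaldehyde | O=Cc1c(OC)cc(OCc2ccccc2)cc1OC | intermediate
3 | isobutylmagnesium bromide | CC(C)C[Mg]Br | starting material
4 | rac-1-[4-(benzyloxy)-2,6-dimethoxyphenyl]-3-methylbutan-1-ol | CC(C)CC(O)c1c(OC)cc(OCc2ccccc2)cc1OC | intermediate
5 | 1-[4-(benzyloxy)-2,6-dimethoxyphenyl]-3-methylbutan-1-one | CC(C)CC(=O)c1c(OC)cc(OCc2ccccc2)cc1OC | intermediate
6 | 1-(4-hydroxy-2,6-dimethoxyphenyl)-3-methylbutan-1-one | CC(C)CC(=O)c1c(OC)cc(O)cc1OC | intermediate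
7 | isovaleraldehyde (3-methylbutanal) | CC(C)CC=O | starting material
8 | 2-isopropylacrolein (3-methyl-2-methylidenebutanal) | CC(C)C(=C)C=O | intermediate
9 | (2S)-2-{[6-hydroxy-2,4-dimethoxy-3-(3-methylbutanoyl)phenyl]methyl}-3-methylbutanal (open-chain aldehyde, not isolated) | CC(C)CC(=O)c1c(OC)cc(O)c(c1OC)C[C@@H](C(C)C)C=O | intermediate
10 | 1-[(3S)-2-hydroxy-5,7-dimethoxy-3-(propan-2-yl)-3,4-dihydro-2H-chromen-6-yl]-3-methylbutan-1-one (both C2 epimers) | CC(C)CC(=O)c1c(OC)cc2c(c1OC)C[C@@H](C(C)C)C(O)O2 | intermediate
11 | 2,4-diformylphloroglucinol (2,4,6-trihydroxybenzene-1,3-dicarbaldehyde) | O=Cc1c(O)cc(O)c(C=O)c1O | starting material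
12 | ring-B ortho-quinone methide of the open-chain form, (S) at the isopropyl-bearing carbon (not isolated) | CC(C)CC(=O)c1c(OC)cc(O)c(c1OC)C[C@@H](C(C)C)C=C1C(=O)C(C=O)=C(O)C(C=O)=C1O | intermediate
13 | 5-[(2R,3S)-5,7-dimethoxy-6-(3-methylbutanoyl)-3-(propan-2-yl)-3,4-dihydro-2H-chromen-2-yl]-2,4,6-trihydroxybenzene-1,3-dicarbaldehyde | CC(C)CC(=O)c1c(OC)cc2c(c1OC)C[C@@H](C(C)C)[C@H](c1c(O)c(C=O)c(O)c(C=O)c1O)O2 | intermediate
14 | 5-[(2R,3S)-5,7-dihydroxy-6-(3-methylbutanoyl)-3-(propan-2-yl)-3,4-dihydro-2H-chromen-2-yl]-2,4,6-trihydroxybenzene-1,3-dicarbaldehyde | CC(C)CC(=O)c1c(O)cc2c(c1O)C[C@@H](C(C)C)[C@H](c1c(O)c(C=O)c(O)c(C=O)c1O)O2 | target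

## Step count and least certain steps

Total step count: 8. Longest linear sequence: 7 steps (steps 1, 2, 3, 4, 6, 7, 8 from 1); step 5 is a one-step branch.

**Step 6 (key step, carries the label).** The most likely failure is poor face selectivity in the protonation of the enamine. The neighbouring phenol hydroxyl can hand its proton to C3 through a six-membered transition state without the catalyst taking part. Slow addition to the acyl-deactivated ring, second alkylation at C8, and acid-mediated condensation of the lactol with a second molecule of phenol are further risks.

Fallback by known chemistry, setting out from 6 and returning at 10: magnesium-mediated ortho-formylation of 6 (MgCl2, Et3N, paraformaldehyde, MeCN, reflux) should give 6-hydroxy-2,4-dimethoxy-3-(3-methylbutanoyl)benzaldehyde F1. Benzylation (BnBr, K2CO3, DMF) then gives the benzyl ether aldehyde F2, and NaBH4 in MeOH/THF at −20 °C reduces the aldehyde in preference to the hindered ketone, giving the benzylic alcohol F3. Appel bromination (CBr4, PPh3, CH2Cl2, 0 °C) converts this into the benzylic bromide F4, which is used at once. In an Evans alkylation, the sodium enolate of commercial (S)-4-benzyl-3-(3-methylbutanoyl)-1,3-oxazolidin-2-one (NaN(SiMe3)2, THF, −78 °C) is alkylated by F4 anti to the benzyl group of the chelated Z-enolate, which gives the (2S)-configured imide F5. LiOH/H2O2 in aqueous THF releases the (S)-carboxylic acid F6. Hydrogenolysis (H2, Pd/C, EtOAc) frees the phenol, which lactonises on brief contact with catalytic TsOH to the (3S)-dihydrocoumarin F7. Finally i-Bu2AlH (1.05 equiv, CH2Cl2, −78 °C) reduces the aryl lactone, in preference to the hindered ketone, to lactol 10.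

**Step 7.** The most likely failures are loss of configuration at C3, by enolisation of the open aldehyde or by tautomerisation of the quinone methide to a styrene, and slow C–C bond formation because the aldehyde is masked and the dialdehyde is a weak carbon nucleophile.

Fallback, setting out from 10 and returning at 13: the formyl groups are introduced after the C2–C1′ bond. Lactol 10 is condensed with an excess of phloroglucinol, a far better nucleophile, under cold acid catalysis (BF3·OEt2, CH2Cl2/MeCN, −20 °C). This should give the trans 2-(2,4,6-trihydroxyphenyl)chroman F8 by the same closure. Vilsmeier–Haack formylation (POCl3, DMF, 0 °C; aqueous hydrolysis) then fills the two free positions of the trihydroxyphenyl ring, which are much more reactive than C8 of the etherified ring A, to give 13.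

**Step 8.** The most likely failures are incomplete cleavage of the second ether once the first phenoxide has tied the ketone up in a boron chelate, and Lewis-acid opening of the C2–O1 bond with loss of material.

Fallback, setting out from 6 and returning at 14: the ethers are removed before any stereocentre or labile bond exists. BBr3 (CH2Cl2, −78 °C to rt) converts 6 into 3-methyl-1-(2,4,6-trihydroxyphenyl)butan-1-one F9. The annulation of step 6 with 8 is run on this triol to give the trihydroxy lactol F10, and the condensation of step 7 with 11 then leads directly to 14. The price is that closure through a hydroxyl ortho to the ketone is no longer excluded; it is disfavoured only by the hydrogen bond of that hydroxyl to the carbonyl group, so a chromatographic separation must be expected.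

**Step 2.** The most likely failures are hydride transfer from the β-branched Grignard reagent to the hindered aldehyde (reduction in place of addition), and ionisation of the trialkoxybenzylic carbinol during work-up.

Fallback, setting out from 2 and returning at 5: the carbinol stage is bypassed. Aldehyde 2 is converted with I2 and aqueous NH3 in THF into 4-(benzyloxy)-2,6-dimethoxybenzonitrile F11. Reagent 3 is added to the nitrile (THF/toluene, reflux, CuBr cat.), and the ketimine is hydrolysed with warm aqueous HCl to ketone 5.

## Further compounds

F1 | step 6 | 6-hydroxy-2,4-dimethoxy-3-(3-methylbutanoyl)benzaldehyde | CC(C)CC(=O)c1c(OC)cc(O)c(C=O)c1OC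
F2 | step 6 | 6-(benzyloxy)-2,4-dimethoxy-3-(3-methylbutanoyl)benzaldehyde | CC(C)CC(=O)c1c(OC)cc(OCc2ccccc2)c(C=O)c1OC
F3 | step 6 | 1-[4-(benzyloxy)-3-(hydroxymethyl)-2,6-dimethoxyphenyl]-3-methylbutan-1-one | CC(C)CC(=O)c1c(OC)cc(OCc2ccccc2)c(CO)c1OC
F4 | step 6 | 1-[4-(benzyloxy)-3-(bromomethyl)-2,6-dimethoxyphenyl]-3-methylbutan-1-one | CC(C)CC(=O)c1c(OC)cc(OCc2ccccc2)c(CBr)c1OC
F5 | step 6 | (4S)-4-benzyl-3-[(2S)-2-{[6-(benzyloxy)-2,4-dimethoxy-3-(3-methylbutanoyl)phenyl]methyl}-3-methylbutanoyl]-1,3-oxazolidin-2-one | CC(C)CC(=O)c1c(OC)cc(OCc2ccccc2)c(c1OC)C[C@@H](C(C)C)C(=O)N1[C@@H](Cc2ccccc2)COC1=O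
F6 | step 6 | (2S)-2-{[6-(benzyloxy)-2,4-dimethoxy-3-(3-methylbutanoyl)phenyl]methyl}-3-methylbutanoic acid | CC(C)CC(=O)c1c(OC)cc(OCc2ccccc2)c(c1OC)C[C@@H](C(C)C)C(O)=O
F7 | step 6 | (3S)-5,7-dimethoxy-6-(3-methylbutanoyl)-3-(propan-2-yl)-3,4-dihydro-2H-chromen-2-one | CC(C)CC(=O)c1c(OC)cc2c(c1OC)C[C@@H](C(C)C)C(=O)O2
F8 | step 7 | 2-[(2R,3S)-5,7-dimethoxy-6-(3-methylbutanoyl)-3-(propan-2-yl)-3,4-dihydro-2H-chromen-2-yl]benzene-1,3,5-triol | CC(C)CC(=O)c1c(OC)cc2c(c1OC)C[C@@H](C(C)C)[C@H](c1c(O)cc(O)cc1O)O2
F9 | step 8 | 3-methyl-1-(2,4,6-trihydroxyphenyl)butan-1-one | CC(C)CC(=O)c1c(O)cc(O)cc1O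
F10 | step 8 | 1-[(3S)-2,5,7-trihydroxy-3-(propan-2-yl)-3,4-dihydro-2H-chromen-6-yl]-3-methylbutan-1-one (both C2 epimers) | CC(C)CC(=O)c1c(O)cc2c(c1O)C[C@@H](C(C)C)C(O)O2
F11 | step 2 | 4-(benzyloxy)-2,6-dimethoxybenzonitrile | N#Cc1c(OC)cc(OCc2ccccc2)cc1OC
A1 | alternative 1 | (4S,5S)-4,5-dicyclohexyl-2-{[6-(methoxymethoxy)-2,4-dimethoxy-3-(3-methylbut-1-yn-1-yl)phenyl]methyl}-1,3,2-dioxaborolane | CC(C)C#Cc1c(OC)cc(OCOC)c(c1OC)CB1O[C@@H](C2CCCCC2)[C@H](C2CCCCC2)O1
A2 | alternative 1 | dichloromethyllithium | [Li]C(Cl)Cl
A3 | alternative 1 | isopropylmagnesium bromide | CC(C)[Mg]Br
A4 | alternative 1 | (4S,5S)-4,5-dicyclohexyl-2-{(2S)-1-[6-(methoxymethoxy)-2,4-dimethoxy-3-(3-methylbut-1-yn-1-yl)phenyl]-3-methylbutan-2-yl}-1,3,2-dioxaborolane | CC(C)C#Cc1c(OC)cc(OCOC)c(c1OC)C[C@@H](C(C)C)B1O[C@@H](C2CCCCC2)[C@H](C2CCCCC2)O1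
A5 | alternative 2 | 3,5-dimethoxy-4-(3-methylbut-1-yn-1-yl)-2-(trimethylsilyl)phenyl trifluoromethanesulfonate | CC(C)C#Cc1c(OC)cc(OS(=O)(=O)C(F)(F)F)c([Si](C)(C)C)c1OC
A6 | alternative 2 | methyl (2S,3R)-3-[3,5-bis(1,3-dioxolan-2-yl)-2,4,6-trimethoxyphenyl]-3-hydroxy-2-(propan-2-yl)propanoate | COC(=O)[C@@H](C(C)C)[C@H](c1c(OC)c(C2OCCO2)c(OC)c(C2OCCO2)c1OC)O
A7 | alternative 2 | (2R,3S)-2-[3,5-bis(1,3-dioxolan-2-yl)-2,4,6-trimethoxyphenyl]-5,7-dimethoxy-6-(3-methylbut-1-yn-1-yl)-3-(propan-2-yl)-2,3-dihydro-4H-chromen-4-one | CC(C)C#Cc1c(OC)cc2c(c1OC)C(=O)[C@@H](C(C)C)[C@H](c1c(OC)c(C3OCCO3)c(OC)c(C3OCCO3)c1OC)O2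
A8 | alternative 3 | 1-[(3S)-2-hydroxy-5,7-dimethoxy-3-(propan-2-yl)-3,4-dihydro-2H-chromen-6-yl]-3-methylbutan-1-one (identical with 10) | CC(C)CC(=O)c1c(OC)cc2c(c1OC)C[C@@H](C(C)C)C(O)O2
A9 | alternative 3 | 2,4,6-trihydroxybenzene-1,3-dicarbaldehyde (identical with 11) | O=Cc1c(O)cc(O)c(C=O)c1O
A10 | alternative 3 | 5-[(2R,3S)-5,7-dimethoxy-6-(3-methylbutanoyl)-3-(propan-2-yl)-3,4-dihydro-2H-chromen-2-yl]-2,4,6-trihydroxybenzene-1,3-dicarbaldehyde (identical with 13) | CC(C)CC(=O)c1c(OC)cc2c(c1OC)C[C@@H](C(C)C)[C@H](c1c(O)c(C=O)c(O)c(C=O)c1O)O2
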